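Atoms keep their germacrane numbers throughout: C1 ketone, C2=C3 enol ether, C4=C15, C5–OH, C6–O lactone, C7, C8 ester, C9, C10 (bearing C14 and the bridging oxygen), C11–C13 lactone arm.
Retrosynthetic cuts, in order: C4=C15 (back to a C15 isobutyrate); C6–O and C5–O (back to an E-C5=C6 alkene and a C12 ester); C2=C3 (back to the oxolanone); C3–C4 with C1–C6 rejoined (retro oxy-Cope); then O–C3, C1–C2, C11–C13, C10–O, C7–C11 and C5–C6, ending at 4-methoxy-3-methylphenol.
Enabling feature: the C1 carbonyl is 1,5-related to the anti C5/C6 dioxygen pattern, which is a disguised E-alkene, and the furanone oxygen already ties C3 to C10. The ten-membered ring C1–C10 therefore folds back onto a cis-fused hexahydrobenzofuran-3a-ol whose cyclohexane (C1, C6, C7, C8, C9, C10) bears the three centres that survive (C7, C8, C10).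
Forward ring order: cyclohexane from the arene by dearomatisation; dihydrofuran by alkynol cycloisomerisation; ten-membered carbocycle by four-atom expansion of the cyclohexane with the ether bridge in place; butyrolactone last, by epoxide opening.
Stereochemistry: C6 of the cyclohexane comes from a rhodium/(R)-BINAP conjugate addition. C7, C10, C8 and C1 follow by relay (trans alkylation, hydroxyl-directed epoxidation, hydroxyl-directed anti reduction, axial acetylide addition). C5 and C6 of the target come from the planar sense of the E-alkene born in the rearrangement (outer-face epoxidation, invertive lactonisation).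
Key step: step 14

Remark on the chemistry: C11 is formed as a mixture of epimers in step 10 and is left undefined in names and SMILES until it becomes sp2 in step 19. TBS = tert-butyldimethylsilyl.

Step 1
Reactants: 1 4-methoxy-3-methylphenol
Product: 2 4,4-dimethoxy-3-methylcyclohexa-2,5-dien-1-one
Conditions: PhI(OAc)2 (1.05 equiv), MeOH, 0 °C to rt
Reagents that add atoms: methanol (CO)
Why: Oxidative dearomatisation of a para-alkoxyphenol with a hypervalent iodine reagent, in which methanol captures the ring carbon that already bears OMe, is the standard entry to quinone monoketals and leaves the future C8 carbonyl free while the future C1 carbonyl is masked, with no stereocentre formed.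

Step 2
Reactants: 2 4,4-dimethoxy-3-methylcyclohexa-2,5-dien-1-one; 3 (E)-3-(TBSO)prop-1-enylboronic acid pinacol ester
Product: 4 C6-alkenyl enone ketal (6R)
Conditions: [RhCl(C2H4)2]2 (2.5 mol %), (R)-BINAP (5.5 mol %), KOH (20 mol %), dioxane/H2O 10:1, 35 °C
Reagents that add atoms: none
Why: Hayashi–Miyaura asymmetric 1,4-addition, a reaction known for quinone monoketals, should insert only the unsubstituted enone arm because the methyl-bearing β-carbon is too hindered, and (R)-BINAP, which leads to the R product with cyclohex-2-enone, should by the same facial sense set C6 as R, while the nearly neutral medium avoids loss of methanol and rearomatisation.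

Step 3
Reactants: 4 C6-alkenyl enone ketal; 5 tert-butyl bromoacetate
Product: 7 trans-6,7-disubstituted enone ketal (6S,7S), via lithium dienolate 6 (not isolated)
Conditions: LiN(iPr)2 (1.1 equiv), THF, −78 °C; then 5 (1.5 equiv), DMPU, −78 to −40 °C
Reagents that add atoms: none
Why: Kinetic α'-deprotonation of the enone gives the cross-conjugated enolate, and its SN2 alkylation by the reactive bromoacetate takes place on the face away from the adjacent C6 alkenyl group, which sets C7 trans to C6, the arrangement that is also thermodynamically preferred.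

Step 4
Reactants: 7 trans-6,7-disubstituted enone ketal
Product: 8 C8 allylic alcohol (8R; hydroxyl trans to the C7 chain)
Conditions: NaBH4, CeCl3·7H2O, MeOH, −78 to −40 °C
Reagents that add atoms: none
Why: Luche 1,2-reduction, in which axial hydride delivery to the half-chair that keeps both side chains equatorial should give the pseudo-equatorial C8 alcohol, trans to the C7 chain and therefore on the ring face that carries the C6 alkenyl group.

Step 5
Reactants: 8 C8 allylic alcohol
Product: 9 9,10-epoxy alcohol (oxirane cis to C8–OH; 9R,10R)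
Conditions: VO(acac)2 (5 mol %), t-BuOOH (1.5 equiv, decane), CH2Cl2, 0 °C to rt
Reagents that add atoms: tert-butyl hydroperoxide (CC(C)(C)OO)
Why: Vanadium-catalysed epoxidation directed by the allylic hydroxyl delivers oxygen syn to C8–OH, which places the C10–O bond on the face of the C6 alkenyl group, and it ignores the side-chain alkene, whose oxygen is silylated.

Step 6
Reactants: 9 9,10-epoxy alcohol
Product: 10 9,10-epoxy 8-ketone
Conditions: Dess–Martin periodinane, NaHCO3, CH2Cl2, 0 °C to rt
Reagents that add atoms: none
Why: Dess–Martin oxidation under bicarbonate buffer converts the now dispensable C8 carbinol into the ketone without opening the epoxide or the ketal and touches no other stereocentre.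

Step 7
Reactants: 10 9,10-epoxy 8-ketone
Product: 11 C10 tertiary β-hydroxy ketone (10R)
Conditions: SmI2 (2.2 equiv), THF/MeOH, −78 °C
Reagents that add atoms: none
Why: Reductive opening of an α,β-epoxy ketone with divalent samarium proceeds by ketyl formation, cleavage of the Cα–O bond at C9 and protonation of the samarium enolate by methanol, so the C10–O bond and its configuration are retained.

Step 8
Reactants: 11 C10 tertiary β-hydroxy ketone
Product: 12 1,3-anti diol (8R,10R)
Conditions: Me4NBH(OAc)3 (5 equiv), MeCN/AcOH 1:1, −30 °C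
Reagents that add atoms: none
Why: Evans–Saksena reduction, in which the borohydride exchanges an acetate for the C10 hydroxyl and delivers hydride within the complex to the carbonyl face on that side, gives the 1,3-anti diol with C8–OH cis to the C7 chain, and the same face is also the sterically open one when the C10 methyl group is axial.

Step 9
Reactants: 12 1,3-anti diol
Product: 13 C8 TBS ether with free C10 hydroxyl
Conditions: TBSCl (1.3 equiv), imidazole, DMF, rt
Reagents that add atoms: tert-butyldimethylsilyl chloride (CC(C)(C)[Si](C)(C)Cl)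
Why: Silylation with TBSCl and imidazole discriminates between the secondary C8 hydroxyl and the hindered tertiary C10 hydroxyl, which must stay free for steps 12 and 13, and prompt protection also forestalls lactonisation of C8–OH onto the cis C7 ester arm.

Step 10
Reactants: 13 C8 TBS ether; 14 N,N-dimethylmethyleneiminium iodide (Eschenmoser's salt)
Product: 16 Mannich-base ester ketal, via dilithio alkoxide-enolate 15 (not isolated)
Conditions: LiN(iPr)2 (3 equiv), THF, −78 °C; then 14 (3 equiv), −78 °C to rt; aq NaHCO3
Reagents that add atoms: none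
Why: Mannich aminomethylation of the ester enolate with Eschenmoser's salt installs C13 as a base-stable mask of the α-methylene group, the C10 alkoxide adding to the iminium ion only reversibly, and the new C11 centre is formed as an inconsequential epimer mixture.

Step 11
Reactants: 16 Mannich-base ester ketal
Product: 17 α-hydroxy ketone (C1 carbonyl unmasked)
Conditions: PPTS (1.5 equiv), acetone/H2O 9:1, 40 °C; aq NaHCO3 work-up
Reagents that add atoms: water (O)
Why: Mild acid hydrolysis of the dimethyl ketal with a pyridinium salt, one equivalent of which is taken up by the amine, is much faster than cleavage of TBS ethers or of the tert-butyl ester, and C6, now α to the ketone, already holds its more stable trans relation to C7 so that reversible enolisation cannot erode it.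

Step 12
Reactants: 17 α-hydroxy ketone; 18 ethynylmagnesium bromide
Product: 19 C1 ethynyl carbinol (1S; alkyne cis to C10–OH)
Conditions: LaCl3·2LiCl (1.1 equiv), THF, 0 °C; then 18 (4 equiv), −78 to 0 °C; aq NH4Cl
Reagents that add atoms: none
Why: Lanthanide-assisted 1,2-addition of an alkynyl Grignard reagent to an enolisable ketone, in which the first equivalent forms the C10 alkoxide, its chelate with the C1 carbonyl places C10–O equatorial and the C10 methyl axial, and the slim acetylide enters axially, anti to that methyl group, while in the other chair the opposite face is blocked by the axial C7 chain, so that the alkyne should end up cis to the C10 oxygen and to the C6 alkenyl group.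

Step 13
Reactants: 19 C1 ethynyl carbinol
Product: 20 cis-fused 7a-methylhexahydrobenzofuran-3a-ol (3aS,4S,5R,6R,7aR)
Conditions: Mo(CO)6 (30 mol %), Et3N/Et2O, hν (350 nm) to form (Et3N)Mo(CO)5; then 19, rt; filtration through Et3N-deactivated alumina, used at once
Reagents that add atoms: none
Why: Endo-selective cycloisomerisation of a but-3-yn-1-ol unit through a molybdenum vinylidene, in which the C10 hydroxyl adds to the terminal carbon C3 and amine-mediated protodemetalation releases the 2,3-dihydrofuran, gives the cis ring fusion dictated by the cis C2/C10–O arrangement of step 12 and creates no stereocentre.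

Step 14
Reactants: 20 cis-fused 7a-methylhexahydrobenzofuran-3a-ol
Product: 23 bridged ten-membered ketone (3R,4R,5E,7R,8R,10R), via potassium alkoxide 21 (not isolated), via potassium enolate 22 (not isolated)
Conditions: KN(SiMe3)2 (1.05 equiv), 18-crown-6 (1.2 equiv), THF, 0 °C to rt; then AcOH (1.2 equiv), −78 °C
Reagents that add atoms: none
Why: Proposed new method: KN(SiMe3)2 removes the only acidic proton to give the alkoxide, whose charge weakens the allylic C1–C6 bond so that a concerted [3,3] shift through C3=C2–C1–C6–C5=C4 forms C3–C4 as C1–C6 breaks, and the resulting C1 enolate is protonated at C2 by the cold acid quench before it can expel the C3 oxygen. Nearest precedents are two classes of alkoxide-accelerated Cope rearrangement, namely 1,2-dialkenylcyclohexan-1-ols that expand to (E)-cyclodec-5-en-1-ones and 1-allylcycloalk-2-en-1-ols in which the ring alkene is the carbinol-side partner, whereas a substrate that combines both and whose ring alkene is a cyclic enol ether has not been described. The ten-membered carbocycle C1–C10 closes by four-atom expansion of the cyclohexane rather than by end-to-end cyclisation, and the five-membered ether ring passes through intact to become the C3–O–C10 bridge of an 11-oxabicyclo[6.2.1]undec-3-en-9-one. C3 is fixed by suprafacial bonding on the dihydrofuran face that bears C6 and C9, and C4 by the E geometry of the side-chain alkene in a chair array that keeps CH2OTBS pseudo-equatorial, both centres being erased later. The step needs the chair rather than the boat array, E rather than Z C5=C6 in one planar sense, and [3,3] rather than [1,3] migration or fragmentation: the cis ring fusion forces the ring oxygen and C10 into pseudo-axial sites, the C8–C9 tether then allows C7 only the pseudo-equatorial site at C6 (hence E), and the roughly 60° C2–C1–C6–C5 dihedral of the cyclohexane chair with C10–O and the alkenyl group axial matches the chair array and brings C3 and C4 within bonding range. One equivalent of base leaves the tert-butyl ester, the β-amino group and both silyl ethers untouched.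

Step 15
Reactants: 23 bridged ten-membered ketone
Product: 24 C8,C15 diol
Conditions: HF·pyridine, pyridine/THF, 0 °C to rt
Reagents that add atoms: none
Why: Fluoride-mediated desilylation in a buffered acidic medium removes both TBS ethers without the basic conditions that could trigger β-elimination of the amine or of the C3 oxygen or lactonisation of a C8 alkoxide.

Step 16
Reactants: 24 C8,C15 diol
Product: 25 C8,C15 bis-isobutyrate ketone
Conditions: i-PrCOCl (3 equiv), pyridine, DMAP (cat.), CH2Cl2, 0 °C to rt
Reagents that add atoms: isobutyryl chloride (CC(C)C(=O)Cl)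
Why: DMAP-catalysed acylation esterifies the primary C15 and the secondary C8 hydroxyl alike, which installs the C8 ester of the target and at the same time a latent leaving group at C15 that is inert as long as C2–C3 is saturated.

Step 17
Reactants: 25 C8,C15 bis-isobutyrate ketone
Product: 26 C1 trimethylsilyl enol ether
Conditions: TMSOTf (1.5 equiv), Et3N (4 equiv), CH2Cl2, −20 to 0 °C
Reagents that add atoms: trimethylsilyl triflate (C[Si](C)(C)OS(=O)(=O)C(F)(F)F)
Why: Soft enolisation with TMSOTf and triethylamine can only occur toward C2 because C10 is quaternary, and at or below 0 °C ketone silylation should outpace attack of the silyl triflate on the tert-butyl ester.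

Step 18
Reactants: 26 C1 trimethylsilyl enol ether
Product: 27 3(2H)-furanone bis-isobutyrate (4R,5E,7R,8R,10R)
Conditions: Pd(OAc)2 (1.2 equiv), MeCN, rt; carried forward without delay
Reagents that add atoms: none
Why: Saegusa–Ito dehydrogenation, in which divalent palladium binds C2 on the exposed face of the oxolane, the face that also carries the C3 hydrogen, so that syn β-hydride elimination gives the furanone under essentially neutral conditions that spare the now labile C15 ester, a full equivalent of Pd(OAc)2 compensating for coordination by the amine.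

Step 19
Reactants: 27 3(2H)-furanone bis-isobutyrate
Product: 29 tert-butyl C11=C13 acrylate, via amine N-oxide 28 (not isolated)
Conditions: mCPBA (1.0 equiv), NaHCO3, CH2Cl2, −20 °C; then rt
Reagents that add atoms: none
Why: Amine oxidation by one equivalent of peracid is far faster than epoxidation, and the N-oxide of the β-amino ester undergoes Cope elimination through a five-membered syn transition state at C11–H on warming, which unveils C11=C13 and removes the undefined C11 centre.

Step 20
Reactants: 29 tert-butyl C11=C13 acrylate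
Product: 30 trans-5,6-epoxide (5S,6S)
Conditions: mCPBA (1.3 equiv), NaHCO3, CH2Cl2, 0 °C
Reagents that add atoms: 3-chloroperoxybenzoic acid (O=C(OO)c1cccc(Cl)c1)
Why: Prilezhaev epoxidation picks the only electron-rich alkene (the furanone and acrylate alkenes are deactivated), and because the inner face of E-C5=C6 looks across the ring toward C1, oxygen should be delivered stereospecifically to the outer face to give the trans 5S,6S epoxide.

Step 21
Reactants: 30 trans-5,6-epoxide
Product: 31 5-hydroxy-6,12-olide with C4 still sp3 (4S,5S,6R,7R,8R,10R)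
Conditions: CF3CO2H, CH2Cl2, 0 °C
Reagents that add atoms: none
Why: Acid-promoted 5-exo opening of the epoxide by the carbonyl oxygen of the neighbouring tert-butyl ester, a lactonisation with loss of the tert-butyl group as isobutene, attacks C6 from the side opposite the epoxide oxygen, so that C6 is inverted to R and the lactone is cis-fused at C6/C7, while C5 keeps its C–O bond and becomes the 5S alcohol.

Step 22
Reactants: 31 5-hydroxy-6,12-olide
Product: 32 target CNP0384113.1 (5S,6R,7R,8R,10R)
Conditions: DBU (1.1 equiv), CH2Cl2, −40 to −10 °C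
Reagents that add atoms: none
Why: Vinylogous E1cB elimination, in which DBU removes the C4 hydrogen that is γ to the furanone carbonyl and the extended enolate expels the C15 isobutyrate, a far better leaving group than the C5 hydroxyl, gives C4=C15 at a temperature that should spare the α-methylene lactone and all remaining stereocentres.

Compound list
1 | 4-methoxy-3-methylphenol | COc1ccc(O)cc1C | starting material
2 | 4,4-dimethoxy-3-methylcyclohexa-2,5-dien-1-one | COC1(OC)C=CC(=O)C=C1C | intermediate
3 | (E)-3-(tert-butyldimethylsilyloxy)prop-1-enylboronic acid pinacol ester | CC(C)(C)[Si](C)(C)OC/C=C/B1OC(C)(C)C(C)(C)O1 | starting material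
4 | (5R)-5-[(E)-3-(TBSO)prop-1-enyl]-4,4-dimethoxy-3-methylcyclohex-2-en-1-one (6R in germacrane numbering) | O=C1C=C(C)C(OC)(OC)[C@@H](/C=C/CO[Si](C)(C)C(C)(C)C)C1 | intermediate
5 | tert-butyl bromoacetate | CC(C)(C)OC(=O)CBr | starting material
6 | lithium C7=C8 dienolate of 4 | [Li]OC1=C[C@H](/C=C/CO[Si](C)(C)C(C)(C)C)C(OC)(OC)C(C)=C1 | intermediate
7 | tert-butyl 2-[(1S,6S)-6-[(E)-3-(TBSO)prop-1-enyl]-5,5-dimethoxy-4-methyl-2-oxocyclohex-3-en-1-yl]acetate (6S,7S; side chains trans) | O=C1C=C(C)C(OC)(OC)[C@@H](/C=C/CO[Si](C)(C)C(C)(C)C)[C@@H]1CC(=O)OC(C)(C)C | intermediate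
8 | tert-butyl 2-[(1S,2R,6S)-6-[(E)-3-(TBSO)prop-1-enyl]-2-hydroxy-5,5-dimethoxy-4-methylcyclohex-3-en-1-yl]acetate (8R; OH trans to the C7 chain) | O[C@H]1C=C(C)C(OC)(OC)[C@@H](/C=C/CO[Si](C)(C)C(C)(C)C)[C@@H]1CC(=O)OC(C)(C)C | intermediate
9 | 9,10-epoxide of 8 with the oxirane cis to C8–OH (6S,7S,8R,9R,10R) | O[C@H]1[C@H]2O[C@@]2(C)C(OC)(OC)[C@@H](/C=C/CO[Si](C)(C)C(C)(C)C)[C@@H]1CC(=O)OC(C)(C)C | intermediate
10 | 9,10-epoxy 8-ketone derived from 9 (6S,7S,9S,10R) | O=C1[C@H]2O[C@@]2(C)C(OC)(OC)[C@@H](/C=C/CO[Si](C)(C)C(C)(C)C)[C@@H]1CC(=O)OC(C)(C)C | intermediate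
11 | tert-butyl 2-[(1S,4R,6S)-6-[(E)-3-(TBSO)prop-1-enyl]-4-hydroxy-5,5-dimethoxy-4-methyl-2-oxocyclohexyl]acetate | O=C1C[C@@](C)(O)C(OC)(OC)[C@@H](/C=C/CO[Si](C)(C)C(C)(C)C)[C@@H]1CC(=O)OC(C)(C)C | intermediate
12 | tert-butyl 2-[(1S,2R,4R,6S)-6-[(E)-3-(TBSO)prop-1-enyl]-2,4-dihydroxy-5,5-dimethoxy-4-methylcyclohexyl]acetate (hydroxyls 1,3-anti) | O[C@@H]1C[C@@](C)(O)C(OC)(OC)[C@@H](/C=C/CO[Si](C)(C)C(C)(C)C)[C@@H]1CC(=O)OC(C)(C)C | intermediate
13 | tert-butyl 2-[(1S,2R,4R,6S)-2-(TBSO)-6-[(E)-3-(TBSO)prop-1-enyl]-4-hydroxy-5,5-dimethoxy-4-methylcyclohexyl]acetate | CC(C)(C)[Si](C)(C)O[C@@H]1C[C@@](C)(O)C(OC)(OC)[C@@H](/C=C/CO[Si](C)(C)C(C)(C)C)[C@@H]1CC(=O)OC(C)(C)C | intermediate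
14 | N,N-dimethylmethyleneiminium iodide (Eschenmoser's salt) | C=[N+](C)C.[I-] | starting material
15 | dilithio derivative of 13 (C10 lithium alkoxide, C11=C12 lithium ester enolate) | CC(C)(C)[Si](C)(C)O[C@@H]1C[C@@](C)(O[Li])C(OC)(OC)[C@@H](/C=C/CO[Si](C)(C)C(C)(C)C)[C@@H]1C=C(O[Li])OC(C)(C)C | intermediate
16 | tert-butyl 2-[(1R,2R,4R,6S)-2-(TBSO)-6-[(E)-3-(TBSO)prop-1-enyl]-4-hydroxy-5,5-dimethoxy-4-methylcyclohexyl]-3-(dimethylamino)propanoate (C11 epimers) | CC(C)(C)[Si](C)(C)O[C@@H]1C[C@@](C)(O)C(OC)(OC)[C@@H](/C=C/CO[Si](C)(C)C(C)(C)C)[C@@H]1C(CN(C)C)C(=O)OC(C)(C)C | intermediate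
17 | tert-butyl 2-[(1R,2R,4R,6S)-2-(TBSO)-6-[(E)-3-(TBSO)prop-1-enyl]-4-hydroxy-4-methyl-5-oxocyclohexyl]-3-(dimethylamino)propanoate | CC(C)(C)[Si](C)(C)O[C@@H]1C[C@@](C)(O)C(=O)[C@@H](/C=C/CO[Si](C)(C)C(C)(C)C)[C@@H]1C(CN(C)C)C(=O)OC(C)(C)C | intermediate
18 | ethynylmagnesium bromide | C#C[Mg]Br | starting material
19 | tert-butyl 2-[(1R,2R,4R,5S,6S)-2-(TBSO)-6-[(E)-3-(TBSO)prop-1-enyl]-5-ethynyl-4,5-dihydroxy-4-methylcyclohexyl]-3-(dimethylamino)propanoate (alkyne cis to C10–OH and to the alkenyl group) | CC(C)(C)[Si](C)(C)O[C@@H]1C[C@@](C)(O)[C@@](O)(C#C)[C@@H](/C=C/CO[Si](C)(C)C(C)(C)C)[C@@H]1C(CN(C)C)C(=O)OC(C)(C)C | intermediate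
20 | tert-butyl 2-[(3aS,4S,5R,6R,7aR)-6-(TBSO)-4-[(E)-3-(TBSO)prop-1-enyl]-3a-hydroxy-7a-methyl-3a,4,5,6,7,7a-hexahydro-1-benzofuran-5-yl]-3-(dimethylamino)propanoate (cis-fused) | CC(C)(C)[Si](C)(C)O[C@@H]1C[C@@]2(C)OC=C[C@@]2(O)[C@@H](/C=C/CO[Si](C)(C)C(C)(C)C)[C@@H]1C(CN(C)C)C(=O)OC(C)(C)C | intermediate
21 | potassium 3a-alkoxide of 20 | CC(C)(C)[Si](C)(C)O[C@@H]1C[C@@]2(C)OC=C[C@@]2(O[K])[C@@H](/C=C/CO[Si](C)(C)C(C)(C)C)[C@@H]1C(CN(C)C)C(=O)OC(C)(C)C | intermediate
22 | potassium C1=C2 enolate of 23 | CC(C)(C)[Si](C)(C)O[C@@H]1C[C@@]2(C)O[C@H](C=C2O[K])[C@@H](CO[Si](C)(C)C(C)(C)C)/C=C/[C@@H]1C(CN(C)C)C(=O)OC(C)(C)C | intermediate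
23 | tert-butyl 2-[(1R,2R,3E,5R,6R,8R)-6-(TBSO)-2-(TBSO-methyl)-8-methyl-9-oxo-11-oxabicyclo[6.2.1]undec-3-en-5-yl]-3-(dimethylamino)propanoate (germacrane 3R,4R,5E,7R,8R,10R) | CC(C)(C)[Si](C)(C)O[C@@H]1C[C@@]2(C)O[C@H](CC2=O)[C@@H](CO[Si](C)(C)C(C)(C)C)/C=C/[C@@H]1C(CN(C)C)C(=O)OC(C)(C)C | intermediate
24 | C8,C15 diol obtained from 23 by removal of both TBS groups | O[C@@H]1C[C@@]2(C)O[C@H](CC2=O)[C@@H](CO)/C=C/[C@@H]1C(CN(C)C)C(=O)OC(C)(C)C | intermediate
25 | C8,C15 bis-isobutyrate of 24 | CC(C)C(=O)O[C@@H]1C[C@@]2(C)O[C@H](CC2=O)[C@@H](COC(=O)C(C)C)/C=C/[C@@H]1C(CN(C)C)C(=O)OC(C)(C)C | intermediate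
26 | C1 trimethylsilyl enol ether (C1=C2) of 25 | CC(C)C(=O)O[C@@H]1C[C@@]2(C)O[C@H](C=C2O[Si](C)(C)C)[C@@H](COC(=O)C(C)C)/C=C/[C@@H]1C(CN(C)C)C(=O)OC(C)(C)C | intermediate
27 | 3(2H)-furanone bis-isobutyrate, an 11-oxabicyclo[6.2.1]undeca-1(10),3-dien-9-one (4R,5E,7R,8R,10R) with the Mannich-base tert-butyl ester at C7 | CC(C)C(=O)O[C@@H]1C[C@@]2(C)OC(=CC2=O)[C@@H](COC(=O)C(C)C)/C=C/[C@@H]1C(CN(C)C)C(=O)OC(C)(C)C | intermediate
28 | dimethylamine N-oxide of 27 | CC(C)C(=O)O[C@@H]1C[C@@]2(C)OC(=CC2=O)[C@@H](COC(=O)C(C)C)/C=C/[C@@H]1C(C[N+](C)(C)[O-])C(=O)OC(C)(C)C | intermediate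
29 | tert-butyl acrylate (C11=C13) derived from 27 (4R,5E,7R,8R,10R) | CC(C)C(=O)O[C@@H]1C[C@@]2(C)OC(=CC2=O)[C@@H](COC(=O)C(C)C)/C=C/[C@@H]1C(=C)C(=O)OC(C)(C)C | intermediate
30 | trans-5,6-epoxide of 29 (4S,5S,6S,7R,8R,10R) | CC(C)C(=O)O[C@@H]1C[C@@]2(C)OC(=CC2=O)[C@@H](COC(=O)C(C)C)[C@@H]3O[C@H]3[C@@H]1C(=C)C(=O)OC(C)(C)C | intermediate
31 | (4S,5S,6R,7R,8R,10R)-5-hydroxy-8,15-bis(isobutyryloxy)-1-oxo-3,10-epoxygermacra-2,11(13)-dien-12,6-olide (cis-fused lactone) | C=C1C(=O)O[C@@H]2[C@H]1[C@H](OC(=O)C(C)C)C[C@@]1(C)OC(=CC1=O)[C@@H](COC(=O)C(C)C)[C@@H]2O | intermediate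
32 | (5S,6R,7R,8R,10R)-5-hydroxy-8-isobutyryloxy-1-oxo-3,10-epoxygermacra-2,4(15),11(13)-trien-12,6-olide (CNP0384113.1) | C=C1C(=O)O[C@@H]2[C@H]1[C@H](OC(=O)C(C)C)C[C@@]1(C)OC(=CC1=O)C(=C)[C@@H]2O | target

Total step count: 22. Longest linear sequence: 22 steps (1 to 32). Compounds 3, 5, 14 and 18 are purchased.

Steps most likely to fail

Step 14. The alkoxide may fragment, undergo a [1,3] shift, or not react at all, because the enol ether is held in a five-membered ring with imperfect overlap to the C1–C6 bond. The fallback uses the known alkoxide-accelerated oxy-Cope rearrangement of 1-alkynyl-2-alkenylcycloalkanols and postpones the ether bridge.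
- It sets out from 19. With KN(SiMe3)2 (2.2 equiv) and 18-crown-6 in THF, 19 should rearrange through its dialkoxide, making the same C3–C4 bond and breaking the same C1–C6 bond.
- The resulting allenolate is protonated to the ten-membered 10-hydroxy-2,5-dien-1-one F1.
- Transannular oxa-Michael addition of the C10 hydroxyl to C3 (catalytic DBU, toluene) can only give the cis-bridged oxolanone, and comes back to the route at 23.

Step 20. Rotation of the E-alkene through the ring could interconvert the planar-chiral conformers, so peracid attack may show poor facial selectivity. The fallback replaces substrate control by reagent control.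
- It sets out from 29 and uses a Shi epoxidation with the L-sorbose-derived enantiomer of the fructose-type ketone, taken stoichiometrically (KHSO5, NaHCO3 buffer near pH 8, MeCN/H2O, 0 °C). This pH avoids premature loss of the C15 ester.
- The spiro transition state of this ketone favours the face of an E-alkene that leads to the S,S epoxide, so the reagent should pick out the matching conformer.
- It comes back to the route at 30. No compound outside the list is made (entry F0).

Step 13. The amine may deactivate the catalyst, the hindered tertiary hydroxyl may attack sluggishly, or the propargylic hydroxyl may ionise at the vinylidene stage. The fallback replaces the catalytic vinylidene route by stoichiometric anti-Markovnikov hydration followed by dehydration.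
- It sets out from 19. Hydroboration of the terminal alkyne with excess dicyclohexylborane and oxidation with NaBO3·4H2O bring C3 to the aldehyde level, where it is captured by the C10 hydroxyl as the five-membered lactol F2.
- MsCl/Et3N (CH2Cl2, −40 °C to rt) activates only the anomeric hydroxyl and eliminates toward C2. This comes back to the route at 20.

Further compounds
F1 | step 14 | (4S,5E,7R,8R,10R)-10-hydroxy-1-oxo-8,15-bis(TBSO)germacra-2,5-diene bearing the C11 Mannich-base tert-butyl ester (C2=C3 geometry undefined) | CC(C)(C)[Si](C)(C)O[C@@H]1C[C@@](C)(O)C(=O)C=C[C@@H](CO[Si](C)(C)C(C)(C)C)/C=C/[C@@H]1C(CN(C)C)C(=O)OC(C)(C)C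
F0 | step 20 | none | none
F2 | step 13 | cis-fused octahydrobenzofuran-2,3a-diol (C3 lactol of the hydrated alkyne of 19, anomers undefined) | CC(C)(C)[Si](C)(C)O[C@@H]1C[C@@]2(C)OC(O)C[C@@]2(O)[C@@H](/C=C/CO[Si](C)(C)C(C)(C)C)[C@@H]1C(CN(C)C)C(=O)OC(C)(C)C
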